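The data stem from a simulated flask for an exercise.

North-west is the flask to repeat, and its tris adduct is the reading to watch.

| setting | summer | dusk | midnight | north-west | south |
|---|---|---|---|---|---|
| substrate | 24 mM | 24 mM | 24 mM | 24 mM | 24 mM |
| reagent | 14 mM | 44 mM | 110 mM | 96.0 mM | 19.2 mM |
| capture agent | 24 mM | 24 mM | 24 mM | 24.0 mM | 24.0 mM |
| remark | run made earlier | run made earlier | run made earlier |  |  |
| time |  |  |  | 1.0 h | 1.0 h |

| run | time / min | tris adduct / % | double product / % | substrate / % |
|---|---|---|---|---|
| summer | 8.00 | 5.5 | 8.6 | 60.4 |
| summer | 15.0 | 4.9 | 8.1 | 59.4 |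
| summer | 25.0 | 5.2 | 8.8 | 57.4 |
| summer | 30.0 | 5.6 | 8.5 | 57.7 |
| dusk | 2.50 | 26.5 | 15.7 | 37.1 |
| dusk | 6.00 | 36.2 | 14.9 | 28.7 |
| dusk | 12.0 | 38.6 | 11.7 | 26.6 |
| dusk | 30.0 | 38.1 | 12.8 | 26.0 |
| midnight | 4.00 | 81.0 | 4.1 | 6.6 |
| midnight | 10.0 | 90.4 | 0.2 | 0.9 |
| midnight | 20.0 | 92.4 | 0 | 0.6 |
| midnight | 30.0 | 93.2 | 0.3 | 0.3 |

(each reading ± 0.5 percentage points)



1. which of these holds the largest part of the substrate at the end of north-west (double product / single product / substrate / tris adduct)
2. which of these holds the largest part of the substrate at the end of south (double product / single product / substrate / tris adduct)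
3. how much tris adduct is there at the end of north-west, in percent of the substrate charged

Count equivalents as reagent charged over substrate charged. The dusk run reads 38.6% tris adduct at 12.0 min and 38.1% at 30.0 min, so time has dropped out of that run. Divide gain by gain instead, using last readings. The tris return, the tris adduct gained per added equivalent of reagent, comes to:

summer to dusk: 26 percentage points

dusk to midnight: 20 points

Bound north-west from above first. Its reagent would cover 133% of the substrate at 3 reagent per tris adduct, which is over the whole, so that gives no ceiling. Midnight, with more reagent, ends at 93.2%. Running the summer-to-dusk line on to north-west gives 94.4%, which is higher, so keep midnight as the ceiling.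

Now bound it from below. The summer-to-dusk return is larger than the dusk-to-midnight one. Assume the return keeps falling as reagent is added, and the dusk-to-midnight line runs under the curve:

floor = dusk + return × (north-west equivalents − dusk equivalents) = 81.5%

My bracket for north-west is 81.5% to 93.2%, each end carrying the scatter of the readings.

The forecast says tris adduct for north-west, substrate for south, and tris adduct at 89% (range 82% to 94%), “a little below midnight, with some single product remaining”. Its 89% lies inside my bracket.

The flask gives tris adduct for north-west and substrate for south, at 50.2%.

    substrate + reagent → single product + by-product (k = 0.340 M⁻¹ s⁻¹)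
    reagent + single product → double product + by-product (k = 1.10 M⁻¹ s⁻¹)
    reagent + double product → tris adduct + by-product (k = 0.940 M⁻¹ s⁻¹)
    substrate + single product → side product (k = 0.0600 M⁻¹ s⁻¹)
    single product + capture agent → trapped intermediate (k = 0.0960 M⁻¹ s⁻¹)
    2 reagent → self-condensation product (k = 0.0410 M⁻¹ s⁻¹)

North-west ends at 89.8% tris adduct, inside the bracket, and its return from dusk is 24 points, above the 20 points of the line. Take a neighbour flask, like north-west but with 41 mM substrate and so 2.34 equiv of reagent. Its ceiling from the reagent charge is 78.0%, and its floor from the same return is 48.3%. That neighbour flask gives 53.0% tris adduct, with 18.2% substrate left and reagent, the limiting reagent, at 0%.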